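## Retrosynthetic overview

1. The E-styryl bond is cut last (Heck): vinylcyclohexene 19 + 8-iodo-7-methoxycoumarin 15; the vinyl group of 19 comes from ring aldehyde 18 (Wittig).
2. The cyclohexene of 18, the only carbocycle built in the route, is closed by ring-closing metathesis of acyclic diene aldehyde 17 (E-propenyl + isopropenyl, loss of propene).
3. 17 carries both stereocentres: Claisen rearrangement (chair, 1,3-chirality transfer) of allyl vinyl ether 16, made by copper-catalysed O-vinylation of S-allylic alcohol 7 with E-vinyl iodide 12.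
4. 7: Heck of 6-bromo-7-methoxycoumarin 4 with methyl vinyl ketone, then CBS reduction. 12: isoprenol, tosylate, enyne, carboalumination/iodination. 15: umbelliferone, iodination, O-methylation.
5. Ring order: pyranone ring of the 6-substituted coumarin (step 2), then the cyclohexene (step 11); the 8-substituted coumarin enters preformed.

Assumption: the target is the (1R,2R) isomer read from the SMILES (ring numbered from the quaternary carbon; aryl and styryl groups cis; E styryl bond); numbered compounds are the carbon building blocks, simple reagents stand on the reagent lines.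

## Route

Step 1
Reactants: 1 2-hydroxy-4-methoxybenzaldehyde
Product: 2 5-bromo-2-hydroxy-4-methoxybenzaldehyde
Conditions: Br2, AcOH, rt
Reagents that add atoms: bromine, BrBr
Why: Electrophilic aromatic bromination goes para to the free phenol and ortho to the methoxy group, the most activated and least hindered position.

Step 2
Reactants: 2 5-bromo-2-hydroxy-4-methoxybenzaldehyde
Product: 4 6-bromo-7-methoxy-2H-chromen-2-one, via Z-cinnamate ester 3 (not isolated)
Conditions: Ph3P=CHCO2Et, PhNEt2, reflux (215 °C)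
Reagents that add atoms: (ethoxycarbonylmethylene)triphenylphosphorane, CCOC(=O)C=P(c1ccccc1)(c1ccccc1)c1ccccc1
Why: Wittig olefination of the salicylaldehyde followed by thermal E/Z equilibration and lactonisation of the Z-2-hydroxycinnamate is the standard coumarin annulation and leaves the aryl bromide untouched.

Step 3
Reactants: 4 6-bromo-7-methoxy-2H-chromen-2-one; 5 methyl vinyl ketone
Product: 6 (E)-4-(7-methoxy-2-oxo-2H-chromen-6-yl)but-3-en-2-one
Conditions: Pd(OAc)2 (3 mol %), PPh3, NaHCO3, DMF, 120 °C, sealed tube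
Reagents that add atoms: none
Why: Mizoroki–Heck reaction (oxidative addition of the aryl bromide to zerovalent palladium, insertion at the enone terminus, syn β-hydride elimination) gives the E-enone only.

Step 4
Reactants: 6 (E)-4-(7-methoxy-2-oxo-2H-chromen-6-yl)but-3-en-2-one
Product: 7 6-[(1E,3S)-3-hydroxybut-1-en-1-yl]-7-methoxy-2H-chromen-2-one
Conditions: (R)-2-methyl-CBS-oxazaborolidine (20 mol %), catecholborane, toluene/CH2Cl2, −78 °C; then MeOH, aq NaHCO3
Reagents that add atoms: none
Why: Corey–Bakshi–Shibata reduction with the R catalyst treats the arylvinyl group as the large substituent and gives the S carbinol by 1,2-reduction, the lactone being inert to catecholborane at −78 °C (ee can be raised by recrystallisation).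

Step 5
Reactants: 8 3-methylbut-3-en-1-ol
Product: 9 3-methylbut-3-en-1-yl 4-methylbenzenesulfonate
Conditions: TsCl, Et3N, DMAP (cat.), CH2Cl2, 0 °C to rt
Reagents that add atoms: 4-toluenesulfonyl chloride, Cc1ccc(cc1)S(Cl)(=O)=O
Why: Routine sulfonylation of a primary alcohol turns it into a leaving group.

Step 6
Reactants: 9 3-methylbut-3-en-1-yl 4-methylbenzenesulfonate
Product: 10 2-methylhex-1-en-5-yne
Conditions: lithium acetylide·ethylenediamine, DMSO, 15 °C to rt; distil
Reagents that add atoms: lithium acetylide–ethylenediamine complex, [Li]C#C.NCCN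
Why: SN2 alkylation of acetylide by a primary tosylate in DMSO gives the terminal 1,5-enyne.

Step 7
Reactants: 10 2-methylhex-1-en-5-yne
Product: 12 (E)-1-iodo-2,5-dimethylhexa-1,5-diene, via alkenylalane 11 (not isolated)
Conditions: Me3Al, Cp2ZrCl2 (25 mol %), CH2Cl2, 0 °C to rt; then I2, THF, −30 to 0 °C
Reagents that add atoms: trimethylaluminium, C[Al](C)C; iodine, II
Why: Negishi zirconium-catalysed methylalumination adds Me and Al syn across the terminal alkyne only, and iodinolysis with retention gives the E-iodide with the chain trans to iodine.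

Step 8
Reactants: 13 7-hydroxy-2H-chromen-2-one (umbelliferone)
Product: 14 7-hydroxy-8-iodo-2H-chromen-2-one
Conditions: I2, KI, 20% aq NH3, 0 °C to rt; acidic work-up
Reagents that add atoms: iodine, II
Why: Electrophilic iodination of the phenoxide goes at C8, the ortho position activated by both ring oxygens.

Step 9
Reactants: 14 7-hydroxy-8-iodo-2H-chromen-2-one
Product: 15 8-iodo-7-methoxy-2H-chromen-2-one
Conditions: MeI, K2CO3, acetone, reflux
Reagents that add atoms: iodomethane, CI
Why: Williamson O-methylation of the phenol.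

Step 10
Reactants: 7 6-[(1E,3S)-3-hydroxybut-1-en-1-yl]-7-methoxy-2H-chromen-2-one; 12 (E)-1-iodo-2,5-dimethylhexa-1,5-diene
Product: 17 (2S,3S,4E)-3-(7-methoxy-2-oxo-2H-chromen-6-yl)-2-methyl-2-(3-methylbut-3-en-1-yl)hex-4-enal, via allyl vinyl ether 16 (not isolated)
Conditions: CuI (10 mol %), 3,4,7,8-tetramethyl-1,10-phenanthroline (20 mol %), Cs2CO3, o-xylene, 120 °C, 48 h (12 in 1.3 equiv)
Reagents that add atoms: none
Why: Ullmann-type copper-catalysed C–O vinylation keeps the E geometry of the iodide and the ether undergoes Claisen rearrangement in situ through a chair transition state (carbinol methyl pseudo-equatorial, chain equatorial), so the S carbinol sets both new stereocentres and the E-propenyl group by 1,3-chirality transfer.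

Step 11
Reactants: 17 (2S,3S,4E)-3-(7-methoxy-2-oxo-2H-chromen-6-yl)-2-methyl-2-(3-methylbut-3-en-1-yl)hex-4-enal
Product: 18 (1S,2S)-2-(7-methoxy-2-oxo-2H-chromen-6-yl)-1,4-dimethylcyclohex-3-ene-1-carbaldehyde
Conditions: second-generation Grubbs catalyst RuCl2(H2IMes)(PCy3)(=CHPh) (5 mol %), CH2Cl2 (0.005 M), 40 °C
Reagents that add atoms: none
Why: Ring-closing metathesis between the propenyl and isopropenyl groups forms the trisubstituted cyclohexene with loss of propene, helped by the quaternary centre, while the coumarin double bond is inert and no stereocentre is touched.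

Step 12
Reactants: 18 (1S,2S)-2-(7-methoxy-2-oxo-2H-chromen-6-yl)-1,4-dimethylcyclohex-3-ene-1-carbaldehyde
Product: 19 6-[(1R,6R)-6-ethenyl-3,6-dimethylcyclohex-2-en-1-yl]-7-methoxy-2H-chromen-2-one
Conditions: Ph3PCH3Br, KOtBu, THF, 0 °C to rt
Reagents that add atoms: methyltriphenylphosphonium bromide, C[P+](c1ccccc1)(c1ccccc1)c1ccccc1.[Br-]
Why: Wittig methylenation of the non-enolisable neopentyl aldehyde is faster than any attack on the lactone, and the descriptors change from S,S to R,R only through CIP priorities.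

Step 13
Reactants: 19 6-[(1R,6R)-6-ethenyl-3,6-dimethylcyclohex-2-en-1-yl]-7-methoxy-2H-chromen-2-one; 15 8-iodo-7-methoxy-2H-chromen-2-one
Product: 20 7-methoxy-8-[(E)-2-[(1R,2R)-2-(7-methoxy-2-oxo-2H-chromen-6-yl)-1,4-dimethylcyclohex-3-en-1-yl]ethenyl]-2H-chromen-2-one
Conditions: Pd(OAc)2 (10 mol %), nBu4NCl, NaHCO3, DMF, 85 °C
Reagents that add atoms: none
Why: Mizoroki–Heck arylation under Jeffery conditions puts the aryl group on the terminal carbon, and because the neighbouring carbon is quaternary, syn β-hydride elimination can only give the E-styrene.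

## Compound list

1 | 2-hydroxy-4-methoxybenzaldehyde | COc1ccc(C=O)c(O)c1 | starting material
2 | 5-bromo-2-hydroxy-4-methoxybenzaldehyde | COc1cc(O)c(C=O)cc1Br | intermediate
3 | ethyl (Z)-3-(5-bromo-2-hydroxy-4-methoxyphenyl)prop-2-enoate | CCOC(=O)/C=C\c1cc(Br)c(OC)cc1O | intermediate
4 | 6-bromo-7-methoxy-2H-chromen-2-one | COc1cc2oc(=O)ccc2cc1Br | intermediate
5 | methyl vinyl ketone (but-3-en-2-one) | CC(=O)C=C | starting material
6 | (E)-4-(7-methoxy-2-oxo-2H-chromen-6-yl)but-3-en-2-one | COc1cc2oc(=O)ccc2cc1/C=C/C(C)=O | intermediate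
7 | 6-[(1E,3S)-3-hydroxybut-1-en-1-yl]-7-methoxy-2H-chromen-2-one | COc1cc2oc(=O)ccc2cc1/C=C/[C@H](C)O | intermediate
8 | 3-methylbut-3-en-1-ol (isoprenol) | CC(=C)CCO | starting material
9 | 3-methylbut-3-en-1-yl 4-methylbenzenesulfonate | CC(=C)CCOS(=O)(=O)c1ccc(C)cc1 | intermediate
10 | 2-methylhex-1-en-5-yne | CC(=C)CCC#C | intermediate
11 | [(1E)-2,5-dimethylhexa-1,5-dien-1-yl]dimethylalumane | C[Al](C)/C=C(\C)CCC(C)=C | intermediate
12 | (E)-1-iodo-2,5-dimethylhexa-1,5-diene | I/C=C(\C)CCC(C)=C | intermediate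
13 | 7-hydroxy-2H-chromen-2-one (umbelliferone) | Oc1ccc2ccc(=O)oc2c1 | starting material
14 | 7-hydroxy-8-iodo-2H-chromen-2-one | Oc1ccc2ccc(=O)oc2c1I | intermediate
15 | 8-iodo-7-methoxy-2H-chromen-2-one | COc1ccc2ccc(=O)oc2c1I | intermediate
16 | 6-[(1E,3S)-3-{[(1E)-2,5-dimethylhexa-1,5-dien-1-yl]oxy}but-1-en-1-yl]-7-methoxy-2H-chromen-2-one | COc1cc2oc(=O)ccc2cc1/C=C/[C@H](C)O/C=C(\C)CCC(C)=C | intermediate
17 | (2S,3S,4E)-3-(7-methoxy-2-oxo-2H-chromen-6-yl)-2-methyl-2-(3-methylbut-3-en-1-yl)hex-4-enal | COc1cc2oc(=O)ccc2cc1[C@H](/C=C/C)[C@@](C)(C=O)CCC(C)=C | intermediate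
18 | (1S,2S)-2-(7-methoxy-2-oxo-2H-chromen-6-yl)-1,4-dimethylcyclohex-3-ene-1-carbaldehyde | COc1cc2oc(=O)ccc2cc1[C@@H]1C=C(C)CC[C@]1(C)C=O | intermediate
19 | 6-[(1R,6R)-6-ethenyl-3,6-dimethylcyclohex-2-en-1-yl]-7-methoxy-2H-chromen-2-one | COc1cc2oc(=O)ccc2cc1[C@@H]1C=C(C)CC[C@]1(C)C=C | intermediate
20 | 7-methoxy-8-[(E)-2-[(1R,2R)-2-(7-methoxy-2-oxo-2H-chromen-6-yl)-1,4-dimethylcyclohex-3-en-1-yl]ethenyl]-2H-chromen-2-one | COc1cc2oc(=O)ccc2cc1[C@@H]1C=C(C)CC[C@]1(C)/C=C/c1c(OC)ccc2ccc(=O)oc12 | target

## Step count and risks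

Total step count: 13. Longest linear sequence: 8 steps (1, 2, 3, 4, 10, 11, 12, 13), which is 62% of the total; the other branches are steps 5–7 and steps 8–9.

The three steps most likely to fail:

**Step 10.** The coumarin lactone and the secondary allylic alcohol must survive Cs2CO3 at 120 °C, and the diastereoselectivity rests on clean retention of the vinyl iodide geometry. The fallback sets out from vinyl iodide 12 (with alcohol 7) and comes back to the route at allyl vinyl ether 16, which is then carried to 17. Iodide 12 is borylated with retention (B2pin2, PdCl2(dppf), KOPh, toluene, 50 °C) to (E)-2-(2,5-dimethylhexa-1,5-dien-1-yl)-4,4,5,5-tetramethyl-1,3,2-dioxaborolane F1. This is joined to 7 by an oxidative Chan–Lam-type C–O coupling at room temperature (Cu(OAc)2, Et3N, 4 Å sieves, CH2Cl2, air), giving 16 as an isolated compound. Heating 16 in base-free toluene (120–130 °C, sealed) then effects the Claisen rearrangement to 17.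

**Step 11.** Both olefins are hindered (one 1,1-disubstituted, one internal next to a quaternary carbon), and the free aldehyde can degrade the ruthenium carbene if heating is needed. The fallback sets out from 17 and comes back at 18. NaBH4 (MeOH/THF, −20 °C) reduces only the aldehyde to (2S,3R,4E)-3-(7-methoxy-2-oxo-2H-chromen-6-yl)-2-methyl-2-(3-methylbut-3-en-1-yl)hex-4-en-1-ol F2. The carbinol tolerates forcing metathesis (second-generation Hoveyda–Grubbs catalyst RuCl2(H2IMes)(=CH-C6H4-2-OiPr), toluene, 80–100 °C) to give 6-[(1R,6S)-6-(hydroxymethyl)-3,6-dimethylcyclohex-2-en-1-yl]-7-methoxy-2H-chromen-2-one F3. Dess–Martin periodinane (NaHCO3, CH2Cl2) returns 18.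

**Step 13.** A doubly ortho-substituted aryl iodide has to insert a vinyl group on a quaternary ring carbon, so the Heck reaction may stall. The fallback sets out from aldehyde 18 and iodide 15 and comes back at target 20. Takai olefination of 18 (CrCl2, CHI3, THF, 0 °C to rt) gives 6-[(1R,6S)-6-[(E)-2-iodoethenyl]-3,6-dimethylcyclohex-2-en-1-yl]-7-methoxy-2H-chromen-2-one F4. Miyaura borylation of 15 (B2pin2, PdCl2(dppf), KOAc, dioxane, 80 °C) gives 7-methoxy-8-(4,4,5,5-tetramethyl-1,3,2-dioxaborolan-2-yl)-2H-chromen-2-one F5. Suzuki–Miyaura coupling of F4 with F5 (PdCl2(dppf), K3PO4, DMF, 60 °C) gives 20 with retention of the E geometry.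

## Further compounds

F1 | step 10 | (E)-2-(2,5-dimethylhexa-1,5-dien-1-yl)-4,4,5,5-tetramethyl-1,3,2-dioxaborolane | CC(=C)CC/C(C)=C/B1OC(C)(C)C(C)(C)O1
F2 | step 11 | (2S,3R,4E)-3-(7-methoxy-2-oxo-2H-chromen-6-yl)-2-methyl-2-(3-methylbut-3-en-1-yl)hex-4-en-1-ol | COc1cc2oc(=O)ccc2cc1[C@H](/C=C/C)[C@@](C)(CO)CCC(C)=C
F3 | step 11 | 6-[(1R,6S)-6-(hydroxymethyl)-3,6-dimethylcyclohex-2-en-1-yl]-7-methoxy-2H-chromen-2-one | COc1cc2oc(=O)ccc2cc1[C@@H]1C=C(C)CC[C@]1(C)CO
F4 | step 13 | 6-[(1R,6S)-6-[(E)-2-iodoethenyl]-3,6-dimethylcyclohex-2-en-1-yl]-7-methoxy-2H-chromen-2-one | COc1cc2oc(=O)ccc2cc1[C@@H]1C=C(C)CC[C@]1(C)/C=C/I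
F5 | step 13 | 7-methoxy-8-(4,4,5,5-tetramethyl-1,3,2-dioxaborolan-2-yl)-2H-chromen-2-one | COc1ccc2ccc(=O)oc2c1B1OC(C)(C)C(C)(C)O1
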